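The dihydrobenzofuran is cut at C1–aryl and C10–O. This leads back to a symmetrical chalcone and an aristolane 1(10)-ene-8,9-dione. Everything rests on building ring A (C1–C5, C10) of that dione one carbon short. A commercial enantiopure indenedione supplies C5 and a cyclopentene that lacks C1. In the key step dibromocarbene inserts C1 into the C10=C2 bond of a tricyclic 9-acetoxy β,γ-enone. Cyclopropane opening and loss of HBr then turn the five-membered ring into the cyclohexadiene of ring A in one operation. The step exploits that C1, the only ring A atom bonded to the arene, sits between C10 and C2 and is vinylogous to the C9 oxygen.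

Key step: step 6

Remark: aristolane numbering is used for all terpenoid compounds (ring A = C1–C5, C10; ring B = C5–C10; cyclopropane = C6, C7, C11). α is the face of the C5 methyl group. The (7aR) enantiomer of 1 is taken as commercially available.

Step 1
Reactants: 1 (7aR)-7a-methyl-2,3,7,7a-tetrahydro-1H-indene-1,5(6H)-dione (C4 ketone, C8 enone, ring A still five-membered: C10, C2, C3, C4, C5)
Product: 2 4-methylidene enone (7a-methyl-1-methylidene-1,2,3,6,7,7a-hexahydro-5H-inden-5-one, C5 as in 1)
Conditions: Ph3PCH3Br, KOtBu, THF, 0 °C → rt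
Reagents that add atoms: methyltriphenylphosphonium bromide, C[P+](c1ccccc1)(c1ccccc1)c1ccccc1.[Br-]
Why: Wittig methylenation, in which the saturated C4 carbonyl is far more electrophilic than the vinylogous C8 enone carbonyl and the quaternary C5 stereocentre cannot epimerise.

Step 2
Reactants: 2 4-methylidene enone
Product: 3 cis-4,5-dimethyl enone (1,7a-dimethyl-1,2,3,6,7,7a-hexahydro-5H-inden-5-one, both methyl groups α)
Conditions: H2 (1 atm), RhCl(PPh3)3 (5 mol %), benzene/EtOH, rt
Reagents that add atoms: none
Why: Homogeneous hydrogenation reduces the 1,1-disubstituted alkene and leaves the trisubstituted enone, and hydrogen arrives on the β face opposite the C5 methyl group, which sets C4 with its methyl group α, cis to the C5 methyl.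

Step 3
Reactants: 3 cis-4,5-dimethyl enone
Product: 4 cross-conjugated dienone (1,7a-dimethyl-1,2,3,7a-tetrahydro-5H-inden-5-one, C6=C7 and C9=C10, both methyl groups α)
Conditions: IBX (2.5 equiv), DMSO/fluorobenzene, 75 °C
Reagents that add atoms: none
Why: IBX dehydrogenation of a ketone through its enol, in which C7 is the only sp3 α-carbon, so the C6=C7 bond of the cross-conjugated dienone should form.

Step 4
Reactants: 4 cross-conjugated dienone
Product: 5 1-nor-aristol-9-en-8-one (tricyclic enone; gem-dimethylcyclopropane on C6–C7 on the β face, H6 and H7 α, C4 and C5 methyl groups α)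
Conditions: iPrPh2S+ BF4−, LDA, DME/THF, −78 → −30 °C
Reagents that add atoms: isopropyldiphenylsulfonium tetrafluoroborate, CC(C)[S+](c1ccccc1)c1ccccc1.F[B-](F)(F)F
Why: Corey–Chaykovsky-type cyclopropanation, in which the isopropylide adds to the disubstituted C6=C7 bond and not to fully substituted C10, from the β face anti to the pseudo-axial C5 methyl group, and closure with loss of Ph2S sets C6 and C7.

Step 5
Reactants: 5 1-nor-aristol-9-en-8-one
Product: 7 9-acetoxy-1-nor-aristol-10(2)-en-8-one (alkene now C10=C2 in the five-membered ring; C9 epimers), via potassium alkoxide 6 (not isolated)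
Conditions: KHMDS, THF, −78 °C; 2-(phenylsulfonyl)-3-phenyloxaziridine, −78 °C; then Ac2O, −78 → 0 °C
Reagents that add atoms: 2-(phenylsulfonyl)-3-phenyloxaziridine, O=S(=O)(c1ccccc1)N1OC1c1ccccc1; acetic anhydride, CC(=O)OC(C)=O
Why: Deconjugative α-hydroxylation of an extended enolate, in which the base removes a γ-proton at C2 because C7 is a cyclopropane methine, the dienolate takes oxygen at its α-carbon C9 and so moves the alkene to C10=C2, and acetylation in the same flask blocks ketol isomerisation; the C9 configuration is not controlled and is erased in step 6.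

Step 6
Reactants: 7 9-acetoxy-1-nor-aristol-10(2)-en-8-one
Product: 10 9-acetoxy-1-bromoaristola-1,9-dien-8-one, via dibromocyclopropane 8 (not isolated), via allylic dibromide 9 (not isolated)
Conditions: PhHgCBr3 (2 equiv), benzene, 80 °C; then Et3N, rt
Reagents that add atoms: phenyl(tribromomethyl)mercury, BrC(Br)(Br)[Hg]c1ccccc1
Why: Thermolysis of PhHgCBr3 releases dibromocarbene, which adds in a cheletropic [2+1] step to C10=C2, the only nucleophilic alkene of 7, and closes the cyclopropane C10–C1–C2 on the five-membered ring (8). At 80 °C the bromide endo to the cyclopentane ionises while the C10–C2 bond opposite CBr2 opens by the symmetry-allowed disrotatory two-electron electrocyclic process, so C1 ends between C10 and C2, the ring C10, C2, C3, C4, C5 becomes six-membered ring A, and bromide returns at the less hindered C2 terminus (9). Et3N then removes the C9 proton, which is α to the C8 ketone, and expels the C2 bromide in a vinylogous 1,4-elimination to give the fully conjugated dienone 10. This is the classical dihalocarbene one-carbon ring expansion of cyclopentenes to 2-halocyclohexadienes. No new stereocentre survives because C1, C2, C9 and C10 all end sp2, so the face of carbene attack and the C9 epimer ratio of 7 do not matter, and C4, C5, C6 and C7 are untouched. The selectivity needed is which cyclopropane bond breaks, and orbital symmetry together with the tertiary allylic character of C10 secures the internal one.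

Step 7
Reactants: 10 9-acetoxy-1-bromoaristola-1,9-dien-8-one
Product: 11 9-acetoxyaristola-1,9-dien-8-one
Conditions: Pd(OAc)2 (5 mol %), PPh3, HCO2H, Et3N, DMF, 60 °C
Reagents that add atoms: none
Why: Palladium-catalysed formate hydrogenolysis of an alkenyl bromide (oxidative addition to zerovalent palladium, formate decarboxylation, C–H reductive elimination), which should tolerate the dienone, the enol acetate and the cyclopropane.

Step 8
Reactants: 11 9-acetoxyaristola-1,9-dien-8-one
Product: 12 9-hydroxyaristola-1,9-dien-8-one (diosphenol form of the 1(10)-ene-8,9-dione)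
Conditions: K2CO3, MeOH, 0 °C, argon; then aqueous citric acid
Reagents that add atoms: none
Why: Base-promoted transesterification of the enol acetate frees the diosphenol, which should rest as the hydrogen-bonded 9-hydroxy dienone tautomer.

Step 9
Reactants: 13 1-(2,6-dihydroxy-4-methoxyphenyl)ethanone; 14 4-methoxybenzaldehyde
Product: 15 (E)-2',6'-dihydroxy-4,4'-dimethoxychalcone
Conditions: KOH (aq), EtOH, rt; then cold dilute HCl to pH 5
Reagents that add atoms: none
Why: Claisen–Schmidt aldol condensation, in which E1cB loss of water gives the more stable E-enone and the cold, weakly acidic work-up limits closure to the flavanone.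

Step 10
Reactants: 12 9-hydroxyaristola-1,9-dien-8-one; 15 (E)-2',6'-dihydroxy-4,4'-dimethoxychalcone
Product: 17 1α-aryl-9-hydroxyaristol-9-en-8-one (aryl = C3' of the chalcone; the C1 epimer is also expected), via ene-dione tautomer 16 (not isolated)
Conditions: (PhO)2P(O)OH (10 mol %), (CF3)2CHOH, 40 °C, argon
Reagents that add atoms: none
Why: Friedel–Crafts conjugate addition, in which acid shifts 12 to the ene-dione 16, whose C1 is the β-carbon of the C9 enone and is attacked by either of the two equivalent free positions of symmetrical 15, so only one regioisomer can form; C1 is set reversibly (retro-addition, vinylogous enolisation) and both epimers are carried on.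

Step 11
Reactants: 17 1α-aryl-9-hydroxyaristol-9-en-8-one
Product: 18 target CNP0121765.1
Conditions: PhI(OAc)2 (1.05 equiv), CF3CH2OH, −20 → 0 °C
Reagents that add atoms: none
Why: Oxidative α-aryloxylation through a trivalent-iodine enolate, in which the C9 enol binds iodine and the neighbouring phenol oxygen attacks C10 in a 5-exo closure with loss of PhI to give the 8,9-dione; only an axial aryl group places that oxygen over C10, the axial site at C1 lies on the α face, and the β face is screened by the endo cyclopropane methyl, so C10–O should form α, cis to C1–aryl, while the other C1 epimer re-equilibrates.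

Compound list
1 | (7aR)-7a-methyl-2,3,7,7a-tetrahydro-1H-indene-1,5(6H)-dione | C24=CC(=O)CC[C@@]2(C)C(=O)CC4 | starting material
2 | 4-methylidene enone | C24=CC(=O)CC[C@@]2(C)C(=C)CC4 | intermediate
3 | cis-4,5-dimethyl enone | C24=CC(=O)CC[C@@]2(C)[C@H](C)CC4 | intermediate
4 | cross-conjugated dienone | C24=CC(=O)C=C[C@@]2(C)[C@H](C)CC4 | intermediate
5 | 1-nor-aristol-9-en-8-one | C24=CC(=O)[C@@H]5[C@@H](C5(C)C)[C@@]2(C)[C@H](C)CC4 | intermediate
6 | potassium 9-alkoxide of the 10(2)-en-8-one (C9 epimers) | C24C([O-])C(=O)[C@@H]5[C@@H](C5(C)C)[C@@]2(C)[C@H](C)CC=4.[K+] | intermediate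
7 | 9-acetoxy-1-nor-aristol-10(2)-en-8-one (C9 epimers) | C24C(OC(C)=O)C(=O)[C@@H]5[C@@H](C5(C)C)[C@@]2(C)[C@H](C)CC=4 | intermediate
8 | 1,1-dibromocyclopropane across C10–C2 (new centres erased in the same step) | C246C(OC(C)=O)C(=O)[C@@H]5[C@@H](C5(C)C)[C@@]2(C)[C@H](C)CC4C6(Br)Br | intermediate
9 | 9-acetoxy-1,2-dibromoaristol-1(10)-en-8-one | C24C(OC(C)=O)C(=O)[C@@H]5[C@@H](C5(C)C)[C@@]2(C)[C@H](C)CC(Br)C=4Br | intermediate
10 | 9-acetoxy-1-bromoaristola-1,9-dien-8-one | C24=C(OC(C)=O)C(=O)[C@@H]5[C@@H](C5(C)C)[C@@]2(C)[C@H](C)CC=C4Br | intermediate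
11 | 9-acetoxyaristola-1,9-dien-8-one | C24=C(OC(C)=O)C(=O)[C@@H]5[C@@H](C5(C)C)[C@@]2(C)[C@H](C)CC=C4 | intermediate
12 | 9-hydroxyaristola-1,9-dien-8-one | C24=C(O)C(=O)[C@@H]5[C@@H](C5(C)C)[C@@]2(C)[C@H](C)CC=C4 | intermediate
13 | 1-(2,6-dihydroxy-4-methoxyphenyl)ethanone | CC(=O)c1c(O)cc(OC)cc1O | starting material
14 | 4-methoxybenzaldehyde | COc1ccc(C=O)cc1 | starting material
15 | (E)-2',6'-dihydroxy-4,4'-dimethoxychalcone | COc1ccc(/C=C/C(=O)c2c(O)cc(OC)cc2O)cc1 | intermediate
16 | aristol-1(10)-ene-8,9-dione | C24C(=O)C(=O)[C@@H]5[C@@H](C5(C)C)[C@@]2(C)[C@H](C)CCC=4 | intermediate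
17 | 1α-aryl-9-hydroxyaristol-9-en-8-one | C24=C(O)C(=O)[C@@H]5[C@@H](C5(C)C)[C@@]2(C)[C@H](C)CC[C@@H]4c3c(O)c(C(=O)/C=C/c6ccc(OC)cc6)c(O)cc3OC | intermediate
18 | CNP0121765.1 | COc1ccc(/C=C/C(=O)c2c(O)cc(OC)c3c2O[C@]24C(=O)C(=O)[C@@H]5[C@@H](C5(C)C)[C@@]2(C)[C@H](C)CC[C@H]34)cc1 | target

Total step count: 11. Longest linear sequence: 10 (steps 1–8, 10, 11).

Steps most likely to fail

Step 10. The acyl-deactivated arene may attack the small equilibrium share of the ene-dione tautomer too slowly, and the chalcone may drain into its flavanone.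

Step 11. The electron-rich phenol ring may be over-oxidised, or facial selectivity at C10 may be poor.
- The fallback separates ring closure from oxidation. It sets out from 17 and comes back at 18.
- DBU in toluene should close the phenol onto C10 by a reversible oxa-Michael addition under thermodynamic control to give the 9-hydroxy 8-ketone F7.
- The acyloin of F7 is then oxidised with 1,1,1-triacetoxy-1,1-dihydro-1,2-benziodoxol-3(1H)-one (DMP) and NaHCO3 to 18.

Step 6. Carbene addition may be slow at an alkene flanked by quaternary C5 and the acetoxy-bearing C9, and the substrate may isomerise thermally.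
- The fallback expands the ring before C9 is oxygenated. It sets out from 5 and comes back at 12.
- KOtBu followed by cold aqueous AcOH should deconjugate 5 to the β,γ-enone F1.
- PhHgCBr3 should add to the less crowded alkene of F1 to give the dibromocyclopropane F2, which opens and, with Et3N, loses HBr to give the bromodienone F3.
- Formate hydrogenolysis as in step 7 should give the dienone F4. H2 with RhCl(PPh3)3 should saturate only the disubstituted C1=C2 bond to give the enone F5.
- Deconjugative hydroxylation as in step 5 (without acetylation) should give the 9-hydroxy 1(10)-ene F6. DMP oxidation then gives 16, which enolises to 12.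

Further compounds
F1 | step 6 | 1-nor-aristol-10(2)-en-8-one | C24CC(=O)[C@@H]5[C@@H](C5(C)C)[C@@]2(C)[C@H](C)CC=4
F2 | step 6 | 1,1-dibromocyclopropane across C10–C2 of F1 | C246CC(=O)[C@@H]5[C@@H](C5(C)C)[C@@]2(C)[C@H](C)CC4C6(Br)Br
F3 | step 6 | 1-bromoaristola-1,9-dien-8-one | C24=CC(=O)[C@@H]5[C@@H](C5(C)C)[C@@]2(C)[C@H](C)CC=C4Br
F4 | step 6 | aristola-1,9-dien-8-one | C24=CC(=O)[C@@H]5[C@@H](C5(C)C)[C@@]2(C)[C@H](C)CC=C4
F5 | step 6 | aristol-9-en-8-one | C24=CC(=O)[C@@H]5[C@@H](C5(C)C)[C@@]2(C)[C@H](C)CCC4
F6 | step 6 | 9-hydroxyaristol-1(10)-en-8-one (C9 epimers) | C24C(O)C(=O)[C@@H]5[C@@H](C5(C)C)[C@@]2(C)[C@H](C)CCC=4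
F7 | step 11 | 9-hydroxy 8-ketone (9-dihydro form of 18, C9 epimers) | COc1ccc(/C=C/C(=O)c2c(O)cc(OC)c3c2O[C@]24C(O)C(=O)[C@@H]5[C@@H](C5(C)C)[C@@]2(C)[C@H](C)CC[C@H]34)cc1
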